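The easy step comes first: the south run was charged like grey, so its readings show grey's early days.

| setting | south | north-east | grey | red | amber |
|---|---|---|---|---|---|
| G | 0.10 M | 0.20 M | 0.10 M | 0.10 M (fed, over 2.5 d) | 0.10 M |
| E | 0.060 M | 0.060 M | 0.0600 M | 0.0600 M | 0.0600 M (fed, over 2.5 d) |
| L | 0.25 M | 0.25 M | 0.250 M | 0.250 M | 0.250 M |
| remark | run made earlier | run made earlier | everything together at the start | all else is in the flask from the start; the feed brings no volume worth counting | all else is in the flask from the start; the feed brings no volume worth counting |
| time |  |  | 4.0 d | 4.0 d | 4.0 d |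

- south (time / d: D / %, J / %): 0.125: 2.5, 0.5; 0.333: 10.7, 0.2; 0.625: 22.1, 4.4; 1.04: 28.7, 11.4; 1.67: 27.7, 22.5; 2.08: 27.6, 28.0; 2.50: 22.2, 34.0
- north-east (time / h: D / %, J / %): 1.33: 0, 0.8; 3.00: 2.1, 0; 4.00: 5.2, 1.1; 6.00: 6.1, 0; 8.00: 10.2, 0.2; 10.0: 12.0, 1.6

(scatter of a reading: 1 percentage point)

- the best flask by share of D in D plus J; "all alike" if 1.5 percentage points covers them all (grey / red / amber / all alike)
- share of D in D plus J at the end, grey
- share of D in D plus J at the end, red
- share of D in D plus J at the end, amber



One thing looks wrong in the south run. D reads 28.7% at 1.04 d and 27.6% at 2.08 d, yet J climbs from 11.4% to 28.0% over the same stretch. We read D as a tank: something fills it and J is what drains out. A level stands still when inflow equals outflow, however large the outflow is.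

So we freeze D and [L] over that stretch and treat the drain as pseudo-first-order. Mean D over the slope of J gives 1.76 d, the drain time: the time constant of a D in the tank.

We take every J to have been D once. Then D/(D+J) is the part of what was born that survives, roughly the exponential of minus age over drain time. In grey we put the typical birth where D stops climbing, which gives an age of 2.96 d and a share of 18.7%. A steady feed delays the mean arrival by 1.25 d, so the age becomes 1.71 d and the share 37.9%. Our rule gives red and amber alike.

The forecast says red, with grey 19%, red 31% and amber 29%: “Weak E order penalises amber more, so red narrowly leads.” Our fed share stands higher than both of its fed values.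

The simulation gives grey 22.4%, red 34.2% and amber 36.8%, so amber is best, ahead of red by 2.6 percentage points against a margin of 1.5 points. At 4.00 d, amber holds D 20.4% and J 35.0%, while grey holds D 13.3% and J 46.1%. The drain time turns these shares back into ages: grey 2.63 d and amber 1.76 d, against our 2.96 d and 1.71 d.

    L + D → J (k = 0.130 L mol⁻¹ h⁻¹)
    G + E → X (k = 1.40 L mol⁻¹ h⁻¹)
    L + X → D (k = 0.390 L mol⁻¹ h⁻¹)

The step from L and D to J makes the drain time scale as one over [L]. We read the drain time in the south run at [L] near 0.182 M, counting one L per D and two per J. A neighbour of grey charged with 0.62 M of L averages 0.560 M between its start and its end, so its drain time is 0.574 d, and grey's age then gives a share of 0.576%. The computed share is 1.10%.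

(Readings and results are calculated with made-up constants; scatter was added.)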